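## The problem

Numbering used throughout: ring C1 = CHOAc, C2 and C3 = CH2, C4 = C(CH3)OH, C5 = CH, C6 = C(CH3)2. The chain runs C1′ to C5′ outward from C5; C3′ is the methyl carbinol and C5′ the OCH2 of the aryl ether.

Target 19 has one carbocycle and no ring fusion, so the construction problem is the crowded stretch C4–C5–C6 and the five-carbon chain on C5. It has four stereocentres: C1 (R), C4 (R), C5 (S) and C3′ (R). C4 and C5 are adjacent and can be set together. Because C6 always carries an axial methyl group, the C4 methyl group must be equatorial, which puts the C4 hydroxyl axial, the C5 chain equatorial and the C1 acetoxy group axial. C1 can therefore come from a C1 ketone by equatorial hydride delivery under control of the ring. C3′ is two methylene groups away from C5 and needs reagent control, with only CH3 against a CH2CH2 arm to tell apart. The coumarin (lactone, conjugated alkene) will not survive hydride, ozone or hydroxide and must enter late; the two tertiary alcohols eliminate under acid; the acetate is base-labile. The feature that opens the structure is that C4(OH)–C5–C1′ is an aldol pattern once C1′ is a formyl group, while C1 and C4 are 1,4-related oxygenated carbons. The ring is thus the closed form of an achiral open-chain 4,7-diketo aldehyde, and the C6 gem-dimethyl group next to the nucleophilic carbon acts as a conformational lock.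

## Retrosynthesis

**C1–O acetyl and C5′–O aryl (19 ⇒ 18 ⇒ 16 + 17).** The acetate is removed first, then the aryl ether is cut to tetraol 16 and phenol 17. This keeps the coumarin out of every hydride and ozone step. It needs no protecting group because 16 has exactly one primary, one secondary and two tertiary hydroxyls. The forward reactions must pick the primary hydroxyl for etherification and the secondary one for acylation.

**C5′–O, C1–H and C3′–C4′ (16 ⇒ 14 ⇒ 13 ⇒ 12).** The 2-hydroxyethyl arm is read as an allyl group (ozonolysis, reduction), the C1 carbinol as a ketone, and the C3′–C4′ bond as an allyl addition to the methyl ketone of 12. Cutting C3′–CH3 or C2′–C3′ instead would leave a ketone with two nearly identical arms. The methyl ketone is also the only unhindered carbonyl of 12, so chemoselectivity against the C1 ketone is built in. The forward steps must discriminate the faces of a ketone with CH3 against CH2CH2R, and must deliver hydride equatorially at C1.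

**C1′=C2′ (12 ⇒ 11 ⇒ 9 + 10).** Hydrogenation is undone and the enone 11 is cut by olefination into aldehyde 9 and phosphonate 10. This places C1′ at the aldehyde level, which is the aldol retron, and brings in C2′, C3′ and the C3′ methyl in one piece. The forward reaction must olefinate a hindered β-hydroxy aldehyde without retro-aldol cleavage or epimerisation at C5.

**C4–C5 (9 ⇒ 7 through enamine 8).** Opening the aldol bond removes the ring and both ring stereocentres at once and leads to the achiral triketone 7. A cut at C3–C4 or at C4–O would leave C5 as a stereocentre to be made separately. The C1 carbonyl is kept as a ketone spectator: it cannot be reached by the enamine carbon, it does not condense with the catalyst, and it is needed later for C1. The forward step must use the aldehyde as donor, the methyl ketone as acceptor, and set C4 and C5 in the absolute sense.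

**Both carbonyls of the 1,4-diketo aldehyde and C1–C2 (7 ⇒ 5 ⇒ 4 ⇒ 1 + 2).** The aldehyde C1′ and the C4 ketone are both written as alkenes, giving dienone 5. Its C1–C2 bond is cut to aldehyde 1 (C1, C6, C5, C1′) and bromide 2 (C2, C3, C4 and its methyl) via Grignard reagent 3 and alcohol 4. A furan as latent 1,4-diketone would need aqueous acid with the aldehyde already present, which invites acid-catalysed aldol condensation. Double ozonolysis reveals both carbonyl groups under neutral conditions at the last moment.

## Roads not taken

**Alternative 1: the chain carbinol from an epoxide opened by hydride.** The cut is C3′–O with C4′–H. Epoxy alcohol A1 is made from the (E)-allylic alcohol A2 with t-BuOOH, Ti(O-i-Pr)4 and D-(−)-diisopropyl tartrate. NaAlH2(OCH2CH2OCH3)2 then opens it at C4′ and leaves the C3′ oxygen.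
- Merits: a trisubstituted allylic alcohol is the ideal substrate for the Sharpless epoxidation, and the tartrate fixes C3′ with a predictable sense. In this respect it is more secure than step 7, which must tell CH3 from a CH2CH2 arm.
- Weak points: it is a side-chain tactic and leaves C1, C4 and C5 unsolved. A2 must be geometrically pure, since the E/Z ratio passes directly into C3′. Two silyl ethers must be put on and taken off. Four operations replace the two of steps 7 and 9.
- Comparison: the chosen plan sets brevity and freedom from protecting groups against the higher certainty at C3′, and keeps this chemistry as the fallback for step 7.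

**Alternative 2: the C4 oxygen delivered by an iodolactone tether.** The cut is C4–O. Acid A4 with I2 and NaHCO3 gives the cis-fused iodo γ-lactone A3. The carboxylate adds to C4 of the C3=C4 iodonium ion, and the two-atom tether from C5 forces the oxygen cis to the C5 substituent.
- Merits: the C4/C5 relationship is guaranteed by ring strain, which is more certain than the transition-state preference on which step 4 relies. The lactone carbonyl (C2′) is a handle for the chain.
- Weak points: the iodine must be reduced off, the ketal put on and removed, and the lactone opened and extended by three carbons while freeing the C4 hydroxyl. A4 must already be enantioenriched at C5 by a separate asymmetric step. Its C3=C4 alkene next to a quaternary carbon needs its own synthesis.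
- Comparison: the alternative wins on relative configuration. The chosen plan answers with one catalytic step that makes the ring and both stereocentres in the absolute sense from an achiral three-step precursor.

**Alternative 3: ketone–enone closure with SmI2.** The cut is C3–C4. SmI2 converts the keto enone A6 into ring hydroxy ketone A5 by coupling the C4 ketyl carbon with the terminal carbon C3 of the C1 vinyl ketone in a 6-endo closure. The same gem-dimethyl lock places the C4 methyl group equatorial.
- Merits: it is the most convergent road. The whole chain, with C3′ fixed beforehand from a chiral tertiary carbinol, is in place before the ring forms, so no late ketone allylation is needed. On convergence and on C3′ it is better than the chosen plan.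
- Weak points: C5 of A6 is a stereocentre α to the methyl ketone, so it must be made enantiopure and can epimerise. The vinyl ketone is the more easily reduced carbonyl, so saturation or dimerisation can compete with ketyl formation at C4. The reagent is stoichiometric, two silyl ethers are carried, and A6 (a quaternary carbon between two ketones) is long to make.
- Comparison: the chosen plan sets against it a cheap catalytic ring closure, an achiral precursor and no protecting groups. The price is the reagent-controlled step 7.

Key step: step 4

Remark: in step 7 the 3,3′-Br2-BINOL antipode that gives 3′R is meant; what the route requires is allyl delivery to the Si face of the C3′ carbonyl of 12.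

## Route

Step 1
Reactants: 1 2,2-dimethylpent-4-enal; 2 4-bromo-2-methylbut-1-ene
Product: 4 2,6,6-trimethylnona-1,8-dien-5-ol (racemic), via Grignard reagent 3 (not isolated)
Conditions: Mg, THF, rt; then 1, 0 °C; aq. NH4Cl
Reagents that add atoms: none
Why: Grignard addition of a primary homoallylic organomagnesium to a non-enolisable neopentyl aldehyde forms the C1–C2 bond; the new carbinol centre is racemic and is removed in step 2.

Step 2
Reactants: 4 2,6,6-trimethylnona-1,8-dien-5-ol
Product: 5 2,6,6-trimethylnona-1,8-dien-5-one
Conditions: Dess–Martin periodinane, CH2Cl2, 0 °C → rt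
Reagents that add atoms: none
Why: Dess–Martin oxidation of a hindered secondary alcohol runs under near-neutral conditions and leaves both isolated alkenes untouched.

Step 3
Reactants: 5 2,6,6-trimethylnona-1,8-dien-5-one
Product: 7 3,3-dimethyl-4,7-dioxooctanal, via bis-ozonide 6 (not isolated)
Conditions: O3, CH2Cl2, −78 °C; then Me2S, −78 °C → rt
Reagents that add atoms: ozone, [O-][O+]=O
Why: Ozonolysis with reductive work-up turns the 1,1-disubstituted alkene into the methyl ketone and the vinyl group into the aldehyde in one operation, so the 1,4-diketone and the aldehyde appear together under neutral conditions; 7 is used without storage.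

Step 4
Reactants: 7 3,3-dimethyl-4,7-dioxooctanal
Product: 9 (1S,2R)-2-hydroxy-2,6,6-trimethyl-5-oxocyclohexane-1-carbaldehyde, via proline enamine 8 (not isolated)
Conditions: (S)-proline (20 mol %), CH2Cl2 (0.05 M), rt
Reagents that add atoms: none
Why: (S)-Proline condenses with the aldehyde of 7 much faster than with either ketone and gives the (E)-enamine 8, whose β-carbon (C5) adds to the methyl ketone carbonyl (C4) while the carboxylic acid transfers its proton to the developing alkoxide; hydrolysis of the iminium ion releases 9 and the catalyst. The closest known reaction type is the proline-catalysed 6-enolexo aldolisation of dialdehydes and keto aldehydes. The ring closes in the 6-(enolexo)-exo-trig mode, the only possibility for this enamine, since attack on the C1 ketone would give a three-membered ring. C5 is set by the catalyst: the carboxyl group brings the ketone to the face of the anti enamine on which it sits, which makes C5 S. C4 is set by the ring: in the chair the C4 methyl group avoids the axial C6 methyl group, so the carbonyl oxygen is axial, synclinal to the enamine and still within reach of the acid, and with the formyl carbon equatorial this gives the cis (1S,2R) isomer directly. The step needs donor selectivity, that is the aldehyde enamine and not the enamine of the methyl ketone adding to the aldehyde, which rests on the faster aldehyde condensation and on dilution against intermolecular aldolisation. It also needs kinetic control, which is helped because the formyl group of 9 lies between two fully substituted carbons and re-condenses with proline only slowly, so epimerisation at C5, retro-aldolisation and dehydration through the iminium ion are held back.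

Step 5
Reactants: 9 (1S,2R)-2-hydroxy-2,6,6-trimethyl-5-oxocyclohexane-1-carbaldehyde; 10 dimethyl (2-oxopropyl)phosphonate
Product: 11 (3S,4R)-4-hydroxy-2,2,4-trimethyl-3-[(1E)-3-oxobut-1-en-1-yl]cyclohexan-1-one
Conditions: LiCl, i-Pr2NEt, MeCN, rt
Reagents that add atoms: none
Why: Horner–Wadsworth–Emmons olefination under Masamune–Roush conditions forms the (E)-enone without generating the tertiary alkoxide that would start retro-aldol cleavage, and the phosphonate anion is a more reactive partner for the hindered formyl group than a stabilised ylide; the C1 ketone is too hindered to react.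

Step 6
Reactants: 11 (3S,4R)-4-hydroxy-2,2,4-trimethyl-3-[(1E)-3-oxobut-1-en-1-yl]cyclohexan-1-one
Product: 12 (3S,4R)-4-hydroxy-2,2,4-trimethyl-3-(3-oxobutyl)cyclohexan-1-one
Conditions: H2 (1 atm), Pd/C, EtOAc, rt
Reagents that add atoms: none
Why: Heterogeneous hydrogenation saturates only the conjugated C1′=C2′ bond; from here on C5 has no acidifying neighbour and is configurationally fixed.

Step 7
Reactants: 12 (3S,4R)-4-hydroxy-2,2,4-trimethyl-3-(3-oxobutyl)cyclohexan-1-one
Product: 13 (3S,4R)-4-hydroxy-3-[(3R)-3-hydroxy-3-methylhex-5-en-1-yl]-2,2,4-trimethylcyclohexan-1-one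
Conditions: allyl-B(O-i-Pr)2 (1.5 equiv), 3,3′-Br2-BINOL (15 mol %), PhCH3/PhCF3 3:1, −35 °C; aqueous work-up
Reagents that add atoms: allyldiisopropoxyborane, C=CCB(OC(C)C)OC(C)C
Why: Chiral-diol-catalysed allylboration of a methyl ketone proceeds through a closed chair with the larger CH2CH2 arm equatorial, and the catalyst antipode is the one that sends allyl to the Si face of the C3′ carbonyl to give 3′R; the C1 ketone next to a quaternary carbon is far slower, and a tertiary hydroxyl is tolerated since tertiary alcohols are known additives in this catalysis.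

Step 8
Reactants: 13 (3S,4R)-4-hydroxy-3-[(3R)-3-hydroxy-3-methylhex-5-en-1-yl]-2,2,4-trimethylcyclohexan-1-one
Product: 14 (1R,2S,4R)-2-[(3R)-3-hydroxy-3-methylhex-5-en-1-yl]-1,3,3-trimethylcyclohexane-1,4-diol
Conditions: LiBH(s-Bu)3 (3.5 equiv), THF, −78 → −40 °C; then NaOH, H2O2, 0 °C
Reagents that add atoms: none
Why: A bulky trialkylborohydride reduces an α,α-dimethylcyclohexanone by equatorial attack, as with 4,4-dimethyl-3-oxo terpenoids, and so gives the axial alcohol at C1 (R), trans to the C5 chain; the chair is fixed by the equatorial C4 methyl group and C5 chain.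

Step 9
Reactants: 14 (1R,2S,4R)-2-[(3R)-3-hydroxy-3-methylhex-5-en-1-yl]-1,3,3-trimethylcyclohexane-1,4-diol
Product: 16 (1R,2S,4R)-2-[(3R)-3,5-dihydroxy-3-methylpentyl]-1,3,3-trimethylcyclohexane-1,4-diol, via ozonide 15 (not isolated)
Conditions: O3, CH2Cl2, −78 °C; then NaBH4, MeOH, −78 °C → rt
Reagents that add atoms: ozone, [O-][O+]=O
Why: Ozonolysis of the terminal alkene and borohydride reduction of the ozonide give the primary C5′ hydroxyl; nothing else in 14 reacts with ozone or NaBH4.

Step 10
Reactants: 16 (1R,2S,4R)-2-[(3R)-3,5-dihydroxy-3-methylpentyl]-1,3,3-trimethylcyclohexane-1,4-diol; 17 umbelliferone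
Product: 18 7-{[(3R)-5-[(1S,3R,6R)-3,6-dihydroxy-2,2,6-trimethylcyclohexyl]-3-hydroxy-3-methylpentyl]oxy}-2H-chromen-2-one
Conditions: PPh3, DIAD, THF, 0 °C → rt
Reagents that add atoms: none
Why: Mitsunobu etherification activates only the primary hydroxyl and couples it with the acidic 7-hydroxyl of 17; the axial neopentyl secondary and the two tertiary hydroxyls are not activated, and the coumarin enters after all hydride and ozone steps.

Step 11
Reactants: 18 7-{[(3R)-5-[(1S,3R,6R)-3,6-dihydroxy-2,2,6-trimethylcyclohexyl]-3-hydroxy-3-methylpentyl]oxy}-2H-chromen-2-one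
Product: 19 (1R,3S,4R)-4-hydroxy-3-{(3R)-3-hydroxy-3-methyl-5-[(2-oxo-2H-chromen-7-yl)oxy]pentyl}-2,2,4-trimethylcyclohexyl acetate
Conditions: Ac2O, pyridine, DMAP (cat.), CH2Cl2, rt
Reagents that add atoms: acetic anhydride, CC(=O)OC(C)=O
Why: DMAP-catalysed acetylation takes the single secondary hydroxyl; the two tertiary hydroxyls acylate far more slowly at room temperature, so 19 should result without protection.

## Compound list

1 | 2,2-dimethylpent-4-enal | C=CCC(C)(C)C=O | starting material
2 | 4-bromo-2-methylbut-1-ene | C=C(C)CCBr | starting material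
3 | (3-methylbut-3-en-1-yl)magnesium bromide | C=C(C)CC[Mg]Br | intermediate
4 | 2,6,6-trimethylnona-1,8-dien-5-ol (racemic) | C=C(C)CCC(O)C(C)(C)CC=C | intermediate
5 | 2,6,6-trimethylnona-1,8-dien-5-one | C=C(C)CCC(=O)C(C)(C)CC=C | intermediate
6 | 4,4-dimethyl-1-(3-methyl-1,2,4-trioxolan-3-yl)-5-(1,2,4-trioxolan-3-yl)pentan-3-one (bis-ozonide, stereoisomer mixture) | CC1(CCC(=O)C(C)(C)CC2OCOO2)OCOO1 | intermediate
7 | 3,3-dimethyl-4,7-dioxooctanal | CC(=O)CCC(=O)C(C)(C)CC=O | intermediate
8 | (2S)-1-[(1E)-3,3-dimethyl-4,7-dioxooct-1-en-1-yl]pyrrolidine-2-carboxylic acid | CC(=O)CCC(=O)C(C)(C)/C=C/N1CCC[C@H]1C(=O)O | intermediate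
9 | (1S,2R)-2-hydroxy-2,6,6-trimethyl-5-oxocyclohexane-1-carbaldehyde | O=C1CC[C@@](C)(O)[C@@H](C=O)C1(C)C | intermediate
10 | dimethyl (2-oxopropyl)phosphonate | CC(=O)CP(=O)(OC)OC | starting material
11 | (3S,4R)-4-hydroxy-2,2,4-trimethyl-3-[(1E)-3-oxobut-1-en-1-yl]cyclohexan-1-one | O=C1CC[C@@](C)(O)[C@@H](/C=C/C(C)=O)C1(C)C | intermediate
12 | (3S,4R)-4-hydroxy-2,2,4-trimethyl-3-(3-oxobutyl)cyclohexan-1-one | O=C1CC[C@@](C)(O)[C@@H](CCC(C)=O)C1(C)C | intermediate
13 | (3S,4R)-4-hydroxy-3-[(3R)-3-hydroxy-3-methylhex-5-en-1-yl]-2,2,4-trimethylcyclohexan-1-one | O=C1CC[C@@](C)(O)[C@@H](CC[C@@](C)(O)CC=C)C1(C)C | intermediate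
14 | (1R,2S,4R)-2-[(3R)-3-hydroxy-3-methylhex-5-en-1-yl]-1,3,3-trimethylcyclohexane-1,4-diol | O[C@@H]1CC[C@@](C)(O)[C@@H](CC[C@@](C)(O)CC=C)C1(C)C | intermediate
15 | (1R,2S,4R)-2-[(3R)-3-hydroxy-3-methyl-4-(1,2,4-trioxolan-3-yl)butyl]-1,3,3-trimethylcyclohexane-1,4-diol (ozonide, epimers at the trioxolane carbon) | O[C@@H]1CC[C@@](C)(O)[C@@H](CC[C@@](C)(O)CC2OCOO2)C1(C)C | intermediate
16 | (1R,2S,4R)-2-[(3R)-3,5-dihydroxy-3-methylpentyl]-1,3,3-trimethylcyclohexane-1,4-diol | O[C@@H]1CC[C@@](C)(O)[C@@H](CC[C@@](C)(O)CCO)C1(C)C | intermediate
17 | umbelliferone (7-hydroxy-2H-chromen-2-one) | O=c1ccc2ccc(O)cc2o1 | starting material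
18 | 7-{[(3R)-5-[(1S,3R,6R)-3,6-dihydroxy-2,2,6-trimethylcyclohexyl]-3-hydroxy-3-methylpentyl]oxy}-2H-chromen-2-one | O[C@@H]1CC[C@@](C)(O)[C@@H](CC[C@@](C)(O)CCOc2ccc3ccc(=O)oc3c2)C1(C)C | intermediate
19 | (1R,3S,4R)-4-hydroxy-3-{(3R)-3-hydroxy-3-methyl-5-[(2-oxo-2H-chromen-7-yl)oxy]pentyl}-2,2,4-trimethylcyclohexyl acetate | CC(=O)O[C@@H]1CC[C@@](C)(O)[C@@H](CC[C@@](C)(O)CCOc2ccc3ccc(=O)oc3c2)C1(C)C | target

## Step count and least certain steps

Total: 11 steps. Longest linear sequence: 11 steps (1 and 2 to 19); 10 and 17 enter as purchased compounds.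

**Step 4 (key step).** Three processes can go wrong.
- Closure through the enamine of the methyl ketone onto the aldehyde, which is a better acceptor than a ketone.
- Loss of control over C4 relative to C5. The usual hydrogen-bonded arrangement puts the carbonyl oxygen anti to C6 (equatorial) and the C4 methyl group axial. If it competes with the locked chair, the other diastereomer forms, and any later epimerisation at C5 would turn it into the enantiomeric series.
- Dehydration of the β-hydroxy aldehyde.

Fallback, from 7 back to 9: ring closure with pyrrolidinium acetate gives, after chromatography, the racemic cis aldol F1. Condensation with (1R,2R)-N,N′-dimethyl-1,2-diphenylethane-1,2-diamine converts it into the two diastereomeric aminals F2 (from the 1S,2R aldehyde) and F3 (from the 1R,2S aldehyde). F2 is separated by chromatography and hydrolysed with dilute aqueous HCl in ether to give 9. Stereocontrol by catalysis is thereby replaced by a resolution.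

**Step 7.** The catalyst may discriminate poorly between CH3 and the CH2CH2 arm, and the free C4 hydroxyl may assist an uncatalysed allyl transfer. Either lowers the purity at C3′, which is remote from the ring and hard to correct later.

Fallback, from 12 back to 16:
- Horner–Wadsworth–Emmons olefination of the methyl ketone with triethyl phosphonoacetate and NaH gives the (E)-enoate F4, whose geometrical purity is secured by chromatography.
- LiBH(s-Bu)3 reduces the C1 ketone to the hydroxy enoate F5.
- i-Bu2AlH gives the allylic alcohol F6.
- Sharpless epoxidation with Ti(O-i-Pr)4, D-(−)-diisopropyl tartrate and t-BuOOH gives the epoxy alcohol F7.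
- NaAlH2(OCH2CH2OCH3)2 opens F7 at C4′ and returns tetraol 16.

**Step 5.** Olefination of the formyl group between two fully substituted carbons may be slow, and retro-aldol cleavage or epimerisation at C5 may overtake it.

Fallback, from 9 back to 11: Et3SiOTf and 2,6-lutidine convert 9 into the silyl ether F8, which has no retro-aldol pathway. Olefination with the sodium salt of 10 (NaH, THF) gives the silylated enone F9. HF·pyridine removes the silyl group and returns 11.

**Step 8.** Axial attack may compete and give the equatorial C1 alcohol; the axial C6 methyl group lies on the face the hydride must use.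

Fallback, from 13 back to 14: reagent-controlled Corey–Bakshi–Shibata reduction with (S)-2-methyl-CBS-oxazaborolidine and catecholborane in toluene at −78 °C. With C6 as the large and C2 as the small substituent, this catalyst delivers hydride to the face syn to the C5 chain, and catecholborane spares the terminal alkene. No new compound is involved.

## Further compounds

F1 | step 4 | racemic cis-2-hydroxy-2,6,6-trimethyl-5-oxocyclohexane-1-carbaldehyde, (1S,2R) and (1R,2S) | O=C1CC[C@@](C)(O)[C@@H](C=O)C1(C)C.O=C1CC[C@](C)(O)[C@H](C=O)C1(C)C
F2 | step 4 | (3R,4R)-3-[(4R,5R)-1,3-dimethyl-4,5-diphenylimidazolidin-2-yl]-4-hydroxy-2,2,4-trimethylcyclohexan-1-one | O=C1CC[C@@](C)(O)[C@@H](C2N(C)[C@H](c3ccccc3)[C@@H](c3ccccc3)N2C)C1(C)C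
F3 | step 4 | (3S,4S)-3-[(4R,5R)-1,3-dimethyl-4,5-diphenylimidazolidin-2-yl]-4-hydroxy-2,2,4-trimethylcyclohexan-1-one | O=C1CC[C@](C)(O)[C@H](C2N(C)[C@H](c3ccccc3)[C@@H](c3ccccc3)N2C)C1(C)C
F4 | step 7 | ethyl (2E)-5-[(1S,6R)-6-hydroxy-2,2,6-trimethyl-3-oxocyclohexyl]-3-methylpent-2-enoate | O=C1CC[C@@](C)(O)[C@@H](CC/C(C)=C/C(=O)OCC)C1(C)C
F5 | step 7 | ethyl (2E)-5-[(1S,3R,6R)-3,6-dihydroxy-2,2,6-trimethylcyclohexyl]-3-methylpent-2-enoate | O[C@@H]1CC[C@@](C)(O)[C@@H](CC/C(C)=C/C(=O)OCC)C1(C)C
F6 | step 7 | (1R,2S,4R)-2-[(3E)-5-hydroxy-3-methylpent-3-en-1-yl]-1,3,3-trimethylcyclohexane-1,4-diol | O[C@@H]1CC[C@@](C)(O)[C@@H](CC/C(C)=C/CO)C1(C)C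
F7 | step 7 | (1R,2S,4R)-2-{2-[(2R,3R)-3-(hydroxymethyl)-2-methyloxiran-2-yl]ethyl}-1,3,3-trimethylcyclohexane-1,4-diol | O[C@@H]1CC[C@@](C)(O)[C@@H](CC[C@@]2(C)O[C@@H]2CO)C1(C)C
F8 | step 5 | (1S,2R)-2,6,6-trimethyl-5-oxo-2-[(triethylsilyl)oxy]cyclohexane-1-carbaldehyde | O=C1CC[C@@](C)(O[Si](CC)(CC)CC)[C@@H](C=O)C1(C)C
F9 | step 5 | (3S,4R)-2,2,4-trimethyl-3-[(1E)-3-oxobut-1-en-1-yl]-4-[(triethylsilyl)oxy]cyclohexan-1-one | O=C1CC[C@@](C)(O[Si](CC)(CC)CC)[C@@H](/C=C/C(C)=O)C1(C)C
F0 | step 8 | none | none
A1 | alternative 1 | [(2R,3R)-3-methyl-3-{2-[(1S,3R,6R)-2,2,6-trimethyl-3,6-bis(triethylsilyloxy)cyclohexyl]ethyl}oxiran-2-yl]methanol | CC[Si](CC)(CC)O[C@@H]1CC[C@@](C)(O[Si](CC)(CC)CC)[C@@H](CC[C@@]2(C)O[C@@H]2CO)C1(C)C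
A2 | alternative 1 | (2E)-3-methyl-5-[(1S,3R,6R)-2,2,6-trimethyl-3,6-bis(triethylsilyloxy)cyclohexyl]pent-2-en-1-ol | CC[Si](CC)(CC)O[C@@H]1CC[C@@](C)(O[Si](CC)(CC)CC)[C@@H](CC/C(C)=C/CO)C1(C)C
A3 | alternative 2 | (3aS,7S,7aS)-7-iodo-4,4,7a-trimethylhexahydro-2H-spiro[1-benzofuran-5,2′-[1,3]dioxolan]-2-one | C12(OCCO2)C[C@H](I)[C@@]3(C)OC(=O)C[C@H]3C1(C)C
A4 | alternative 2 | 2-[(9R)-8,10,10-trimethyl-1,4-dioxaspiro[4.5]dec-7-en-9-yl]acetic acid | C12(OCCO2)CC=C(C)[C@@H](CC(=O)O)C1(C)C
A5 | alternative 3 | (3S,4R)-3-{(3R)-5-[(tert-butyldimethylsilyl)oxy]-3-methyl-3-[(triethylsilyl)oxy]pentyl}-4-hydroxy-2,2,4-trimethylcyclohexan-1-one | O=C1CC[C@@](C)(O)[C@@H](CC[C@@](C)(O[Si](CC)(CC)CC)CCO[Si](C)(C)C(C)(C)C)C1(C)C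
A6 | alternative 3 | (5S,8R)-5-acetyl-10-[(tert-butyldimethylsilyl)oxy]-4,4,8-trimethyl-8-[(triethylsilyl)oxy]dec-1-en-3-one | C=CC(=O)C(C)(C)[C@H](CC[C@@](C)(O[Si](CC)(CC)CC)CCO[Si](C)(C)C(C)(C)C)C(C)=O
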